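The runs were generated by integration with made-up constants; scatter was added.

The leftover I started from was the 0.250 M of coupling partner that this flask keeps once 0.84 M of substrate has taken one equivalent. Substrate takes partner to give first product. First product then takes a second partner to give bis adduct, decays to decomposed reagent, or meets capture agent and becomes trapped intermediate. So each substrate that reacts costs one partner, and one more if it ends as bis adduct.

| setting | south-east | south-west | flask |
|---|---|---|---|
| substrate | 0.84 M (fed, over 30 s) | 0.84 M (fed, over 30 s) | 0.84 M (fed, over 30 s) |
| coupling partner | 1.5 M | 2.4 M | 1.09 M |
| capture agent | 0.252 M | 0.252 M | 0.252 M |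
| remark | run made earlier; the fed solution adds 0.20 times the starting volume | run made earlier; the fed solution adds 0.20 times the starting volume | the fed solution adds 0.20 times the starting volume |
| time |  |  | 1.0 h |

| run | time / min | bis adduct / % | trapped intermediate / % |
|---|---|---|---|
| south-east | 3.00 | 65.3 | 10.2 |
| south-east | 10.0 | 71.0 | 12.6 |
| south-east | 15.0 | 70.2 | 13.9 |
| south-east | 25.0 | 69.4 | 13.6 |
| south-east | 40.0 | 70.5 | 13.2 |
| south-east | 50.0 | 69.6 | 13.5 |
| south-east | 60.0 | 70.1 | 13.0 |
| south-west | 3.00 | 85.9 | 5.3 |
| south-west | 10.0 | 86.6 | 5.7 |
| south-west | 15.0 | 87.3 | 6.5 |
| south-west | 25.0 | 87.2 | 5.7 |
| south-west | 40.0 | 87.4 | 6.2 |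
| south-west | 50.0 | 87.2 | 6.0 |
| south-west | 60.0 | 87.3 | 6.1 |

(scatter of a reading: 0.5 percentage points)

- charges are per starting volume, the dose included; the dosed solution carries all of it
- on the list of suspects stand: substrate + coupling partner -> first product; coupling partner + first product -> bis adduct; first product -> decomposed reagent; first product + capture agent -> trapped intermediate
- the reaction counts as stopped when no species that holds the substrate changes by six tenths of a point or more over the second half of the time

- which holds at 1.0 h: what has brought the reaction to rest, or that it has not come to rest (forward and back rates have come level / all of the substrate has reacted / it is still moving / the coupling partner has run out first)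
- amount of bis adduct at 1.0 h, in percent of the substrate charged
- amount of trapped intermediate at 1.0 h, in percent of the substrate charged
- amount of bis adduct if the flask were left three thousand times as long, in percent of the substrate charged

My first estimate spent that leftover on bis adduct, 29.8 % of the substrate, which asks first product to send just that share onward. The south-east run objected. Its bis adduct stood at 70.1 %, so, taking its substrate as consumed, its partner fell from 1.5 M to 0.0712 M, a mean of 0.786 M. Bis adduct over the other exits, per unit of that mean partner, came to 2.98 M⁻¹; I call this the partition number.

In this flask, with partner as limiting reagent falling to about zero, the mean is 0.545 M. The ratio is then 1.63, higher than the 0.425 my first estimate needed. So I reckoned that first product in this flask sends 61.9 % onward, that each reacted substrate costs one partner plus that share, and that the charge converts 80.1 % of the substrate. My estimate for this flask was therefore 19.9 % of the substrate unreacted and 49.6 % bis adduct.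

But the south-west run reads 4.26 M⁻¹, which would give 53.4 % bis adduct in this flask. I kept the south-east number, since by the same balance the south-east partner ended at 0.0712 M, lower than the 0.827 M of the south-west run, and this flask's partner was to fall to about zero as well. The trapped intermediate of the south-east run, 43.5 % of the other exits there, gave me an estimate of 13.3 % trapped intermediate in this flask.

The forecast differed from my reckoning. It held “After 0.84 M goes on the first step, only 0.25 M remains, capping bis adduct near 29.8%.” It said the coupling partner has run out first, with bis adduct 29.6 % (28.5 % to 30.5 %), trapped intermediate 23.7 % (22 % to 25.5 %), and 29.7 % (28.5 % to 31 %) after the long wait.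

The flask gave: the coupling partner has run out first, bis adduct 47.4 %, trapped intermediate 14.9 %, and 47.4 % after the long wait.

    substrate + coupling partner → first product (k = 0.0380 M⁻¹ s⁻¹)
    coupling partner + first product → bis adduct (k = 0.100 M⁻¹ s⁻¹)
    first product → decomposed reagent (k = 0.00930 s⁻¹)
    first product + capture agent → trapped intermediate (k = 0.0450 M⁻¹ s⁻¹)

The flask ended with 0 % of its partner and 17.6 % of its substrate, and its own end state puts the partition number at 2.48 M⁻¹. I carried the south-east number to a neighbour like this flask but charged with 0.27 M of partner. Its mean partner of 0.135 M gives a ratio of 0.403, so 28.7 % goes onward, and the reckoning gives 7.17 % bis adduct with 75.0 % of the substrate unreacted. That neighbour ended with 5.67 % bis adduct and 73.5 % substrate.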